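0.00248 M of target was the first number I reckoned, because this is where the two steps run equally fast. Step 1 goes as k1 times substrate times target squared, step 2 as k2 times substrate. The substrate cancels, so the two are equal when target stands at the square root of k2 over k1, whatever the charge. I call this the switch-on level.

in all of them: time 15 h
- dawn: substrate 0.0020 M
- autumn: substrate 0.0040 M
- spring: substrate 0.0080 M
- noon: substrate 0.015 M
- midnight: substrate 0.030 M

    substrate + 2 target → 3 target (k1 = 180 M⁻² h⁻¹)
    substrate → target (k2 = 0.00111 h⁻¹)

* [target] at the end for dawn, autumn, spring, noon, midnight, in this order
* the shape of the row from first to last (falls, then rises / rises all the way / falls all the way / hardly changes / rises, then falls)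

- two of one species on the left: rate k times its square, two consumed each time
- "hardly changes" means that all values lie within two and a half points (for a concentration: within two and a half percent of the largest)
- run time (dawn): 15 h

**First instants.** No target is charged, so step 1 began at zero and step 2 ran by itself. That is the start of an induction period, the quiet stretch of an autocatalytic reaction. With step 1 set aside, the rate of step 2 integrates in closed form: the fraction of substrate turned into target is one minus exp(−k2 t), which gave 1.65% in 15 h. So hardly any substrate is used.

**The middle.** I watched midnight, the fullest flask, since it makes the most target. At 7.50 h I reckoned 2.49 × 10⁻⁴ M of target there, less than the level. Step 1 then ran at the square of that ratio, 1.00% of step 2.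

**The end.** At 15 h I reckoned 4.95 × 10⁻⁴ M of target in midnight, where step 1 ran at 3.98% of step 2. A steadily growing amount has a square that averages a third of its final value, so step 1 added about 1.33% over the run. That put midnight at 5.02 × 10⁻⁴ M. Dawn stood at 3.30 × 10⁻⁵ M, less than midnight, so I expected the row to rise with the charge.

**The forecast.** The forecast gave 3.300 × 10⁻⁵ M, 6.600 × 10⁻⁵ M, 1.320 × 10⁻⁴ M, 2.490 × 10⁻⁴ M and 5.020 × 10⁻⁴ M, a row that rises all the way. Its ground was that the autocatalytic step “stays barely switched on”.

**The result.** The simulation gave 3.30 × 10⁻⁵ M, 6.61 × 10⁻⁵ M, 1.32 × 10⁻⁴ M, 2.49 × 10⁻⁴ M and 5.02 × 10⁻⁴ M, a row that rises all the way. Midnight still held 98.3% of its substrate at 15 h. Its target, at 5.02 × 10⁻⁴ M, stood below the switch-on level of 0.00248 M. At 150 h, the dawn flask held 3.08 × 10⁻⁴ M of target, still below the level, and that was 15.4% of its charge. The midnight flask at 150 h held 0.0295 M, above the level by a factor of 11.9, and that was 98.2% of its charge.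

(The numbers of this flask come from no measurement.)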